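**Assumption:** (S)-(+)-citramalic acid, L-lactic acid and 10-phenyldecanoic acid are taken as catalogue starting materials. Atom labels follow the target: C1 lactone C=O, C2 CH2, C3 O–CH, C4 and C6 the two methyl-bearing carbons, C5 the CH2 between them, C7 onward the side chain.

## Retrosynthetic overview

1. Target ⇒ lactol of an α-hydroxy-γ-lactone: C2–C3 by Wittig olefination, then C3–O and the lactone C–O by an oxa-Michael/lactonisation cascade; the cis ring fusion relays C4 to C3.
2. α-Hydroxy-γ-lactone ⇒ C4–C5 bond between the enolate of the L-lactic acid pivalaldehyde acetal (C3, C4) and (S)-2-methyl-2-(10-phenyldecyl)oxirane (C5, C6).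
3. Epoxide ⇒ (S)-citramalic acid acetonide + 10-phenyldecanoic acid: C7–C8 bond by anodic mixed Kolbe coupling.
4. Ring order: the O–C6–C5–C4–C3 five-membered ring is made first (as a lactone, then lactol, reclosing as the tetrahydrofuran); the γ-lactone is formed last.

## Route

**Step 1**
Reactants: 1 (S)-citramalic acid; 2 2,2-dimethoxypropane
Product: 3 (S)-2-(2,2,4-trimethyl-5-oxo-1,3-dioxolan-4-yl)acetic acid
Conditions: 2,2-dimethoxypropane, TsOH·H2O (cat.), rt
Reagents that add atoms: 2,2-dimethoxypropane, COC(C)(C)OC (CMe2 unit)
Why: Acid-catalysed transacetalisation gives the five-membered dioxolanone of the α-hydroxy acid (as with malic acid), leaving only the CH2CO2H free; the stereocentre is untouched.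

**Step 2**
Reactants: 3 (3 equiv); 4 10-phenyldecanoic acid (1 equiv)
Product: 5 (S)-2,2,5-trimethyl-5-(10-phenyldecyl)-1,3-dioxolan-4-one
Conditions: Pt anode/Pt cathode, undivided cell, MeOH, Et3N (5 mol%), ca. 150 mA cm⁻², 30–35 °C
Reagents that add atoms: 10-phenyldecanoic acid, OC(=O)CCCCCCCCCc1ccccc1 (gives Ph(CH2)9 after loss of CO2)
Why: Mixed Kolbe electrolysis: anodic decarboxylation gives the two primary radicals, which cross-combine to form C7–C8; the quaternary stereocentre is β to the radical and cannot scramble (precedent: Kolbe cross-couplings of the malic acid dioxolanone acid).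

**Step 3**
Reactants: 5
Product: 6 (S)-2-methyl-12-phenyldodecane-1,2-diol
Conditions: LiAlH4, THF, 0 °C → rt
Reagents that add atoms: none
Why: Hydride reduction of the acylal lactone gives the primary alcohol and frees the tertiary OH (acetone is lost); no bond to the stereocentre is broken.

**Step 4**
Reactants: 6
Product: 7 (S)-2-methyl-2-(10-phenyldecyl)oxirane
Conditions: NaH, N-tosylimidazole, THF, 0 °C → rt
Reagents that add atoms: none
Why: Selective sulfonylation of the primary alkoxide and intramolecular Williamson closure (3-exo-tet) by the tertiary alkoxide; the C–O bond at the stereocentre is retained.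

**Step 5**
Reactants: 8 (S)-lactic acid; 9 pivalaldehyde
Product: 10 (2S,5S)-2-tert-butyl-5-methyl-1,3-dioxolan-4-one (cis)
Conditions: t-BuCHO, TsOH (cat.), H2SO4 (cat.), pentane, reflux (Dean–Stark); crystallise at −78 °C
Reagents that add atoms: pivalaldehyde, CC(C)(C)C=O
Why: Seebach acetalisation under thermodynamic control gives the cis acetal (about 96:4); the lactic acid stereocentre sets the acetal centre.

**Step 6**
Reactants: 10 (2.5 equiv); 7
Product: 11 (3R,5S)-3-hydroxy-3,5-dimethyl-5-(10-phenyldecyl)dihydrofuran-2(3H)-one
Conditions: LDA, THF, −78 °C; then 7, BF3·OEt2, −78 °C; AcOH; then TsOH (cat.), CH2Cl2, rt (−t-BuCHO)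
Reagents that add atoms: none (the acetal carbon leaves as pivalaldehyde)
Why: Proposed new method: the lithium enolate of 10 opens the BF3-activated 2,2-disubstituted epoxide by SN2 attack at its CH2 terminus, forming C4–C5 without touching C6, and the electrophile enters anti to the tert-butyl group (self-regeneration of stereocentres, giving 3R); the released tertiary alcohol then transacylates onto the acylal carbonyl with loss of pivalaldehyde to close the γ-lactone. The closest known chemistry is Seebach alkylation of this enolate with alkyl halides and aldehydes, BF3-assisted epoxide opening by lithium nucleophiles at −78 °C, and Creger's carboxylate-dianion/isobutylene oxide route to α,α,γ,γ-tetrasubstituted butyrolactones; this enolate class has not been shown to open epoxides.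

**Step 7**
Reactants: 11
Product: 12 (3R,5S)-3,5-dimethyl-5-(10-phenyldecyl)tetrahydrofuran-2,3-diol (anomeric mixture)
Conditions: DIBAL-H (2.5 equiv), CH2Cl2, −78 °C
Reagents that add atoms: none
Why: Partial reduction of the γ-lactone to the lactol, with the tetrahedral intermediate stabilised as an aluminium alkoxide at −78 °C; the anomeric centre is inconsequential and C4/C6 are untouched.

**Step 8**
Reactants: 12; 13 methyl (triphenylphosphoranylidene)acetate
Product: 14 plakortolide ether, (3aR,5S,6aR)-5,6a-dimethyl-5-(10-phenyldecyl)tetrahydrofuro[3,2-b]furan-2(3H)-one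
Conditions: Ph3P=CHCO2Me, toluene, 100 °C; then DBU (0.5 equiv), 60 °C
Reagents that add atoms: methyl (triphenylphosphoranylidene)acetate, COC(=O)C=P(c1ccccc1)(c1ccccc1)c1ccccc1 (gives C2 and C1=O; OMe is lost)
Why: Wittig olefination of the open hydroxy-aldehyde gives the dihydroxy enoate; reversible 5-exo oxa-Michael addition of the C6 tertiary OH and lactonisation of the C4 OH (or Z-enoate → butenolide → oxa-Michael) funnel to the only closable, cis-fused product, so C3 (R) is set by C4.

## Compound list

1 | (S)-citramalic acid | C[C@](O)(CC(=O)O)C(=O)O | starting material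
2 | 2,2-dimethoxypropane | COC(C)(C)OC | starting material
3 | (S)-2-(2,2,4-trimethyl-5-oxo-1,3-dioxolan-4-yl)acetic acid | C[C@@]1(CC(=O)O)OC(C)(C)OC1=O | intermediate
4 | 10-phenyldecanoic acid | OC(=O)CCCCCCCCCc1ccccc1 | starting material
5 | (S)-2,2,5-trimethyl-5-(10-phenyldecyl)-1,3-dioxolan-4-one | C[C@@]1(CCCCCCCCCCc2ccccc2)OC(C)(C)OC1=O | intermediate
6 | (S)-2-methyl-12-phenyldodecane-1,2-diol | C[C@@](O)(CO)CCCCCCCCCCc1ccccc1 | intermediate
7 | (S)-2-methyl-2-(10-phenyldecyl)oxirane | C[C@]1(CCCCCCCCCCc2ccccc2)CO1 | intermediate
8 | (S)-lactic acid | C[C@H](O)C(=O)O | starting material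
9 | pivalaldehyde | CC(C)(C)C=O | starting material
10 | (2S,5S)-2-tert-butyl-5-methyl-1,3-dioxolan-4-one | C[C@@H]1O[C@H](C(C)(C)C)OC1=O | intermediate
11 | (3R,5S)-3-hydroxy-3,5-dimethyl-5-(10-phenyldecyl)dihydrofuran-2(3H)-one | C[C@@]1(O)C[C@](C)(CCCCCCCCCCc2ccccc2)OC1=O | intermediate
12 | (3R,5S)-3,5-dimethyl-5-(10-phenyldecyl)tetrahydrofuran-2,3-diol | C[C@@]1(O)C[C@](C)(CCCCCCCCCCc2ccccc2)OC1O | intermediate
13 | methyl (triphenylphosphoranylidene)acetate | COC(=O)C=P(c1ccccc1)(c1ccccc1)c1ccccc1 | starting material
14 | plakortolide ether, (3aR,5S,6aR)-5,6a-dimethyl-5-(10-phenyldecyl)tetrahydrofuro[3,2-b]furan-2(3H)-one | C[C@]1(CCCCCCCCCCc2ccccc2)C[C@@]2(C)OC(=O)C[C@H]2O1 | target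

## Summary

Total steps: 8. Longest linear sequence: 7 (steps 1–4, 6–8).

Three steps most likely to fail:

1. **Step 6 (the proposed new step).** Risks: the enolate decomposes above about −30 °C, BF3 may rearrange the epoxide to the aldehyde, and the quaternary–CH2–quaternary bond is congested. Fallback (known chemistry): convert diol 6 into the α-triethylsilyloxy aldehyde (TESOTf, then Swern oxidation of the primary TES ether), add the enolate of 10 in a Seebach aldol, remove the C5 hydroxyl by Barton–McCombie deoxygenation (xanthate, Bu3SnH/AIBN), and treat with TsOH to give 11.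

2. **Step 2 (mixed Kolbe).** Risks: statistical homodimers, methanolysis of the dioxolanone, and non-Kolbe products. Fallback: drop the electrolysis and set C6 by Seebach alkylation of the D-lactic acid-derived (2R,5R)-dioxolanone enolate with 1-iodo-10-phenyldecane; this gives the tert-butyl acetal analogue of 5 with the same (S) centre, which enters step 3 unchanged.

3. **Step 8 (olefination/oxa-Michael/lactonisation).** Risks: slow Wittig on the hindered lactol and incomplete funnelling of the Michael adducts. Fallback: methylenate 12 (Ph3P=CH2) to (3R,5S)-3,5-dimethyl-15-phenylpentadec-1-ene-3,5-diol, then close both rings by Pd(II)-mediated hydroxycyclisation–carbonylation–lactonisation (PdCl2, CuCl2, CO, NaOAc, AcOH), the route established for plakortone-type 2,6-dioxabicyclo[3.3.0]octan-3-ones.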